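**Retrosynthetic overview**

1. The side chain comes last: the C12–C13 bond is made by Negishi coupling of a C12 alkylzinc with a geometrically defined (E)-enol tosylate (this gives 13Z). Before that, C17 (Wittig at C8), the C4 gem-dimethyl group (MeLi transposition, then cuprate) and the equatorial C2 alcohol (dissolving metal) are set on a trans-decalin vinylogous ester.
2. Ring A (C1–C5, C10) is disconnected to a 3-alkoxycyclobutenone (C4(=O)–C1H=C2(O)–C3H2) and the C5=C10 double bond of a ring B cyclohexene. A thermal cascade (4π ring opening, intramolecular ketene–alkene [2+2], 1,3-acyl shift) inserts C5 and C10 into the C4–C1 bond, so a four-membered ring grows by two atoms into ring A.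
3. Enabling feature: ring A carries its oxygen on C2, 1,3 to the quaternary C4 (a latent cyclohexane-1,3-dione), and ring B carbon C8 (later C8=C17) can hold an oxygen that is 1,3 to C10. O8 therefore carries C2 as an enol ether (six-membered tether ring O8–C2–C1–C10–C9–C8) and steers the ketene to one face of C5=C10.
4. Ring B (C5–C10) comes from ring-closing metathesis of a 1,7-diene made by catalytic asymmetric allylboration of pent-4-enal. This sets C8, from which C10 is relayed; C5, C9 and C2 are then fixed by equilibration or thermodynamic reduction.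
5. Ring order: ring B (step 5), then ring A by ring expansion (step 7), then the side chain (step 19).

Key step: step 7

Remark: labdane numbering is used for all atoms (ring A = C1–C5 and C10; ring B = C5–C10; C17 exocyclic methylene; C18/C19 on C4; C20 on C10; side chain C11–C16).
Assumption: (R)-TRIP is taken to deliver the (4S)-carbinol 8 through the usual chair transition state of acid-catalysed allylboration; should the sense be opposite, the antipodal acid is used.

**Route**

Step 1
Reactants: 1 benzyl prop-2-yn-1-yl ether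
Product: 3 (E)-{[(3-iodoprop-2-en-1-yl)oxy]methyl}benzene, via alkenylzirconocene chloride 2 (not isolated)
Conditions: Cp2Zr(H)Cl, THF, 23 °C; then I2, 0 °C
Reagents that add atoms: iodine, II
Why: Hydrozirconation–iodination: syn addition of Zr–H places zirconium at the alkyne terminus and iodinolysis with retention should give the (E)-vinyl iodide.

Step 2
Reactants: 3 (E)-{[(3-iodoprop-2-en-1-yl)oxy]methyl}benzene; 4 4,4,5,5-tetramethyl-2-(prop-1-en-2-yl)-1,3,2-dioxaborolane
Product: 5 (E)-{[(4-methylpenta-2,4-dien-1-yl)oxy]methyl}benzene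
Conditions: Pd(PPh3)4 (cat.), K2CO3, THF/H2O, 60 °C
Reagents that add atoms: none
Why: Suzuki–Miyaura coupling of an alkenyl iodide with an alkenylboronate proceeds with retention and should give the (E)-2-methyl-1,3-diene.

Step 3
Reactants: 5 (E)-{[(4-methylpenta-2,4-dien-1-yl)oxy]methyl}benzene
Product: 6 2-[(2Z)-5-(benzyloxy)-2-methylpent-2-en-1-yl]-4,4,5,5-tetramethyl-1,3,2-dioxaborolane
Conditions: HBpin, Ni(cod)2 (cat.), PCy3 (cat.), toluene, 23 °C
Reagents that add atoms: pinacolborane, B1OC(C)(C)C(C)(C)O1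
Why: Nickel-catalysed 1,4-hydroboration of a 1,3-diene through its s-cis complex puts boron on C1 and hydrogen on C11 and should give the (Z)-allylboronate (C11 chain cis to CH2B), the geometry that leads to the syn adduct in step 4.

Step 4
Reactants: 6 2-[(2Z)-5-(benzyloxy)-2-methylpent-2-en-1-yl]-4,4,5,5-tetramethyl-1,3,2-dioxaborolane; 7 pent-4-enal
Product: 8 (3S,4S)-3-[2-(benzyloxy)ethyl]-2-methylocta-1,7-dien-4-ol
Conditions: (R)-TRIP (cat.), toluene, 4 Å MS, −30 °C
Reagents that add atoms: none
Why: Chiral-phosphoric-acid-catalysed allylboration through a closed chair transition state, in which the axial (Z)-γ-substituent gives the syn C8/C9 relationship and the catalyst sets the absolute configuration of the C8 carbinol, the only stereocentre of the route made by catalysis.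

Step 5
Reactants: 8 (3S,4S)-3-[2-(benzyloxy)ethyl]-2-methylocta-1,7-dien-4-ol
Product: 9 (1S,2S)-2-[2-(benzyloxy)ethyl]-3-methylcyclohex-3-en-1-ol
Conditions: second-generation Grubbs catalyst (cat.), CH2Cl2, 40 °C
Reagents that add atoms: none
Why: Ring-closing metathesis between the monosubstituted and the 1,1-disubstituted alkene should close ring B with the trisubstituted C5=C10 double bond, leaving the trans C8-OH/C9 chain pair untouched.

Step 6
Reactants: 9 (1S,2S)-2-[2-(benzyloxy)ethyl]-3-methylcyclohex-3-en-1-ol; 10 3-ethoxycyclobut-2-en-1-one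
Product: 11 3-{[(1S,2S)-2-[2-(benzyloxy)ethyl]-3-methylcyclohex-3-en-1-yl]oxy}cyclobut-2-en-1-one
Conditions: PPTS (cat.), toluene, 4 Å MS, 70 °C
Reagents that add atoms: none
Why: Acid-catalysed alkoxy exchange of a vinylogous ester (addition–elimination at C2) driven by removal of ethanol; the C8–O bond is not broken, so C8 keeps its configuration.

Step 7
Reactants: 11 3-{[(1S,2S)-2-[2-(benzyloxy)ethyl]-3-methylcyclohex-3-en-1-yl]oxy}cyclobut-2-en-1-one
Product: 14 bridged keto enol ether with ring A closed, via alkoxyvinylketene 12 (not isolated), via bridged vinylcyclobutanone 13 (not isolated)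
Conditions: toluene (0.005 M), 150 °C, sealed tube
Reagents that add atoms: none
Why: Proposed new method: heating opens the 3-alkoxycyclobutenone by 4π-electrocyclic cleavage of C3–C4 to the (1-alkoxyvinyl)ketene 12, whose ketene C=C adds across C5=C10 in an intramolecular [2+2] (new bonds C4–C5 and C1–C10) to the 2-vinylcyclobutanone 13, and a 1,3-acyl shift of C4 from C1 to C3 then expands this four-membered ring (C4, C1, C10, C5) by C2 and C3 into ring A; in net terms C5 and C10 are inserted into the C4–C1 bond of the original cyclobutenone. The closest known reaction types are the thermal cyclobutenone-to-vinylketene opening with [2+2] capture and ring expansion used in annulations with alkynes, the intramolecular [2+2] cycloaddition of vinylketenes with alkenes, and the thermal and alkoxide-accelerated 1,3-shifts that turn 2-vinylcyclobutanones and 2-vinylcyclobutanols into cyclohexenones and cyclohexenols. In the cycloaddition the tether ring O8–C2–C1–C10–C9–C8 closes six-membered with the ketene α-carbon C1 on the more substituted alkene carbon C10 and the carbonyl carbon C4 on C5 (the electronically preferred orientation and the only one the tether allows), the cyclobutanone closes cis on ring B, and ring A closes in the suprafacial acyl shift with C4 staying on C5. C10 is the one lasting new stereocentre and is dictated by C8: the ketene hangs from the pseudoaxial C8 oxygen and can reach C5=C10 only on the face of that oxygen, which is also the face anti to the pseudoaxial C9 chain; C5 is formed cis to C1 and is corrected in step 9. The step needs the unimolecular capture to outrun ketene dimerisation and the acyl shift to outrun cycloreversion, which high dilution, the reversible generation of the ketene, the 1,3-diaxial proximity of O8 and C10 and the release of cyclobutanone strain should secure. Should the vinylketene instead add as a four-carbon unit in a direct [4+2] manner, the isomeric bridged vinylogous ester converges on the same compound 15 in step 8.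

Step 8
Reactants: 14 bridged keto enol ether with ring A closed
Product: 15 (4aS,5S,6S,8aR)-5-[2-(benzyloxy)ethyl]-6-hydroxy-3-methoxy-4a-methyl-4a,5,6,7,8,8a-hexahydronaphthalen-1(4H)-one
Conditions: PPTS (cat.), MeOH, 23 °C
Reagents that add atoms: methanol, CO
Why: Acid-catalysed methanolysis of the bridging enol ether: protonation at C1, addition of methanol to the C2 oxocarbenium ion, departure of O8 as the free C8 alcohol and loss of H3 should give the conjugated vinylogous ester with OMe on C2 and the carbonyl on C4 (the less hindered regioisomer), with the ring fusion still cis.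

Step 9
Reactants: 15 (4aS,5S,6S,8aR)-5-[2-(benzyloxy)ethyl]-6-hydroxy-3-methoxy-4a-methyl-4a,5,6,7,8,8a-hexahydronaphthalen-1(4H)-one
Product: 17 (4aS,5S,8aS)-5-[2-(benzyloxy)ethyl]-3-methoxy-4a-methyl-4a,7,8,8a-tetrahydronaphthalene-1,6(4H,5H)-dione, via cis-fused diketone 16 (not isolated)
Conditions: Dess–Martin periodinane, CH2Cl2, 23 °C; then NaOMe (cat.), MeOH, 40 °C
Reagents that add atoms: none
Why: Dess–Martin oxidation of the C8 alcohol (so that O8 can no longer add back to C2), then base equilibration at C5 (α to the C4 carbonyl) and C9 (α to the C8 carbonyl) to the trans-fused isomer with an equatorial C9 chain, favoured because both ring A carbons 1,3 to the axial C20 methyl (C2 and C4) are trigonal.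

Step 10
Reactants: 17 (4aS,5S,8aS)-5-[2-(benzyloxy)ethyl]-3-methoxy-4a-methyl-4a,7,8,8a-tetrahydronaphthalene-1,6(4H,5H)-dione
Product: 18 (4aS,5R,8aS)-5-[2-(benzyloxy)ethyl]-3-methoxy-4a-methyl-6-methylidene-4a,5,6,7,8,8a-hexahydronaphthalen-1(4H)-one
Conditions: Ph3PCH3Br, KOtBu, THF, 0 to 50 °C
Reagents that add atoms: methylenetriphenylphosphorane, C=P(c1ccccc1)(c1ccccc1)c1ccccc1
Why: Wittig methylenation of the saturated C8 ketone; the vinylogous ester carbonyl at C4 is inert to the ylide and C5 and C9 already hold their thermodynamic configurations.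

Step 11
Reactants: 18 (4aS,5R,8aS)-5-[2-(benzyloxy)ethyl]-3-methoxy-4a-methyl-6-methylidene-4a,5,6,7,8,8a-hexahydronaphthalen-1(4H)-one
Product: 20 (4aR,8R,8aS)-8-[2-(benzyloxy)ethyl]-4,8a-dimethyl-7-methylidene-4a,5,6,7,8,8a-hexahydronaphthalen-2(1H)-one, via tertiary carbinol 19 (not isolated)
Conditions: MeLi, CeCl3, THF, −78 °C; then 1 M HCl, THF, 0 °C
Reagents that add atoms: methyllithium, [Li]C
Why: Stork–Danheiser transposition: 1,2-addition of MeLi to the vinylogous ester carbonyl and acid hydrolysis with loss of water should put the methyl on C4 and the carbonyl on C2, under conditions too brief and mild to enolise toward C5.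

Step 12
Reactants: 20 (4aR,8R,8aS)-8-[2-(benzyloxy)ethyl]-4,8a-dimethyl-7-methylidene-4a,5,6,7,8,8a-hexahydronaphthalen-2(1H)-one
Product: 21 (4aR,8R,8aR)-8-[2-(benzyloxy)ethyl]-4,4,8a-trimethyl-7-methylideneoctahydronaphthalen-2(1H)-one
Conditions: Me2CuLi (from MeLi and CuI), Et2O, −20 to 0 °C; then aq. NH4Cl
Reagents that add atoms: lithium dimethylcuprate, [Li+].C[Cu-]C
Why: Conjugate addition of the cuprate to the β,β-disubstituted enone (the isophorone precedent) should complete the C4 gem-dimethyl group without creating a stereocentre and without touching the isolated exocyclic alkene.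

Step 13
Reactants: 21 (4aR,8R,8aR)-8-[2-(benzyloxy)ethyl]-4,4,8a-trimethyl-7-methylideneoctahydronaphthalen-2(1H)-one
Product: 22 (2R,4aR,8R,8aR)-8-(2-hydroxyethyl)-4,4,8a-trimethyl-7-methylidenedecahydronaphthalen-2-ol
Conditions: Li, NH3, THF, t-BuOH, −78 to −33 °C; then NH4Cl
Reagents that add atoms: none
Why: Dissolving-metal reduction should give the thermodynamically favoured equatorial C2 alcohol (anti to the axial C19 and C20 methyls, the epimer that hydride reagents would not give) and cleave the benzyl ether in the same operation, while the isolated 1,1-disubstituted alkene is not reduced.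

Step 14
Reactants: 22 (2R,4aR,8R,8aR)-8-(2-hydroxyethyl)-4,4,8a-trimethyl-7-methylidenedecahydronaphthalen-2-ol
Product: 23 (2R,4aR,8R,8aR)-8-(2-iodoethyl)-4,4,8a-trimethyl-7-methylidenedecahydronaphthalen-2-ol
Conditions: PPh3, I2, imidazole, CH2Cl2, 0 °C
Reagents that add atoms: iodine, II
Why: Appel-type iodination is selective for the primary C12 alcohol over the secondary C2 alcohol.

Step 15
Reactants: 23 (2R,4aR,8R,8aR)-8-(2-iodoethyl)-4,4,8a-trimethyl-7-methylidenedecahydronaphthalen-2-ol
Product: 24 triethyl{[(2R,4aR,8R,8aR)-8-(2-iodoethyl)-4,4,8a-trimethyl-7-methylidenedecahydronaphthalen-2-yl]oxy}silane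
Conditions: TESCl, imidazole, DMF, 0 °C
Reagents that add atoms: chlorotriethylsilane, CC[Si](Cl)(CC)CC
Why: Silylation of the C2 alcohol so that the alkylzinc reagent of step 19 is not protonated.

Step 16
Reactants: 25 ethyl 4-chloro-3-oxobutanoate; 26 2-(trimethylsilyl)ethan-1-ol
Product: 27 2-(trimethylsilyl)ethyl 4-chloro-3-oxobutanoate
Conditions: toluene, 110 °C (ethanol distilled off)
Reagents that add atoms: none
Why: Thermal transesterification of a β-keto ester (through the acylketene) driven by removal of ethanol.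

Step 17
Reactants: 27 2-(trimethylsilyl)ethyl 4-chloro-3-oxobutanoate
Product: 28 2-(trimethylsilyl)ethyl 4-(acetyloxy)-3-oxobutanoate
Conditions: KOAc, DMF, 23 °C
Reagents that add atoms: potassium acetate, CC(=O)[O-].[K+]
Why: SN2 displacement of the activated α-chloroketone chloride by acetate.

Step 18
Reactants: 28 2-(trimethylsilyl)ethyl 4-(acetyloxy)-3-oxobutanoate
Product: 29 2-(trimethylsilyl)ethyl (2E)-4-(acetyloxy)-3-[(4-methylbenzenesulfonyl)oxy]but-2-enoate
Conditions: TsCl, N-methylimidazole, Et3N, CH2Cl2, 0 °C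
Reagents that add atoms: 4-methylbenzenesulfonyl chloride, Cc1ccc(cc1)S(Cl)(=O)=O
Why: O-Sulfonylation of the β-keto ester under non-chelating amine conditions should give the (E)-enol tosylate (OTs trans to the ester), which places CH2OAc cis to the ester as the target requires.

Step 19
Reactants: 24 triethyl{[(2R,4aR,8R,8aR)-8-(2-iodoethyl)-4,4,8a-trimethyl-7-methylidenedecahydronaphthalen-2-yl]oxy}silane; 29 2-(trimethylsilyl)ethyl (2E)-4-(acetyloxy)-3-[(4-methylbenzenesulfonyl)oxy]but-2-enoate
Product: 31 2-(trimethylsilyl)ethyl (2Z)-3-[(acetyloxy)methyl]-5-[(1R,4aR,7R,8aR)-5,5,8a-trimethyl-2-methylidene-7-[(triethylsilyl)oxy]decahydronaphthalen-1-yl]pent-2-enoate, via alkylzinc iodide 30 (not isolated)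
Conditions: Zn dust, LiCl, THF, 40 °C; then 29, Pd(OAc)2 (cat.), SPhos (cat.), THF, 23 °C
Reagents that add atoms: none
Why: Zinc insertion into the primary iodide and Negishi sp3–sp2 coupling with the activated enol tosylate proceed with retention of alkene geometry and should set the (13Z) trisubstituted double bond with ester and acetate intact.

Step 20
Reactants: 31 2-(trimethylsilyl)ethyl (2Z)-3-[(acetyloxy)methyl]-5-[(1R,4aR,7R,8aR)-5,5,8a-trimethyl-2-methylidene-7-[(triethylsilyl)oxy]decahydronaphthalen-1-yl]pent-2-enoate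
Product: 32 (2Z)-3-[(acetyloxy)methyl]-5-[(1R,4aR,7R,8aR)-7-hydroxy-5,5,8a-trimethyl-2-methylidenedecahydronaphthalen-1-yl]pent-2-enoic acid
Conditions: TBAF, AcOH (1:1), THF, 0 to 23 °C
Reagents that add atoms: none
Why: Buffered fluoride should cleave the secondary TES ether and the 2-(trimethylsilyl)ethyl ester (β-elimination to ethylene) without hydrolysing the acetate, lactonising the side chain or moving the exocyclic double bond.

**Compound list**

1 | benzyl prop-2-yn-1-yl ether | C#CCOCc1ccccc1 | starting material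
2 | (E)-[3-(benzyloxy)prop-1-en-1-yl]zirconocene chloride (not isolated) | Cl[Zr](/C=C/COCc1ccccc1)(C1C=CC=C1)C1C=CC=C1 | intermediate
3 | (E)-{[(3-iodoprop-2-en-1-yl)oxy]methyl}benzene | I/C=C/COCc1ccccc1 | intermediate
4 | 4,4,5,5-tetramethyl-2-(prop-1-en-2-yl)-1,3,2-dioxaborolane | C=C(C)B1OC(C)(C)C(C)(C)O1 | starting material
5 | (E)-{[(4-methylpenta-2,4-dien-1-yl)oxy]methyl}benzene | C=C(C)/C=C/COCc1ccccc1 | intermediate
6 | 2-[(2Z)-5-(benzyloxy)-2-methylpent-2-en-1-yl]-4,4,5,5-tetramethyl-1,3,2-dioxaborolane | C/C(CB1OC(C)(C)C(C)(C)O1)=C/CCOCc1ccccc1 | intermediate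
7 | pent-4-enal | C=CCCC=O | starting material
8 | (3S,4S)-3-[2-(benzyloxy)ethyl]-2-methylocta-1,7-dien-4-ol (syn) | C=CCC[C@H](O)[C@@H](CCOCc1ccccc1)C(C)=C | intermediate
9 | (1S,2S)-2-[2-(benzyloxy)ethyl]-3-methylcyclohex-3-en-1-ol (ring B; 8-OH trans to the C9 chain) | CC1=CCC[C@H](O)[C@H]1CCOCc1ccccc1 | intermediate
10 | 3-ethoxycyclobut-2-en-1-one | CCOC1=CC(=O)C1 | starting material
11 | 3-{[(1S,2S)-2-[2-(benzyloxy)ethyl]-3-methylcyclohex-3-en-1-yl]oxy}cyclobut-2-en-1-one | CC1=CCC[C@H](OC2=CC(=O)C2)[C@H]1CCOCc1ccccc1 | intermediate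
12 | 3-{[(1S,2S)-2-[2-(benzyloxy)ethyl]-3-methylcyclohex-3-en-1-yl]oxy}buta-1,3-dien-1-one (alkoxyvinylketene; not isolated) | CC1=CCC[C@H](OC(=C)C=C=O)[C@H]1CCOCc1ccccc1 | intermediate
13 | bridged 2-vinylcyclobutanone: four-membered ring C4(=O)–C1–C10–C5 cis-fused to ring B on the O8 face; C1 bears C2(=C3H2)–O–C8; H5, C20 and the C9 chain anti to O8 (not isolated) | O=C1[C@H]2C(=C)O[C@H]3CC[C@@H]1[C@]2(C)[C@@H]3CCOCc1ccccc1 | intermediate
14 | bridged keto enol ether with ring A closed: C4(=O)–C3H2–C2(–O–C8)=C1H–C10–C5; rings A/B cis-fused; H5, C20 and the C9 chain anti to O8 | O=C1CC2=C[C@@]3(C)[C@H](CCOCc4ccccc4)[C@@H](O2)CC[C@@H]13 | intermediate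
15 | (4aS,5S,6S,8aR)-5-[2-(benzyloxy)ethyl]-6-hydroxy-3-methoxy-4a-methyl-4a,5,6,7,8,8a-hexahydronaphthalen-1(4H)-one (cis-fused) | O[C@H]1CC[C@H]2C(=O)C=C(OC)C[C@@]2(C)[C@@H]1CCOCc1ccccc1 | intermediate
16 | (4aS,5S,8aR)-5-[2-(benzyloxy)ethyl]-3-methoxy-4a-methyl-4a,7,8,8a-tetrahydronaphthalene-1,6(4H,5H)-dione (cis-fused; not isolated) | O=C1CC[C@H]2C(=O)C=C(OC)C[C@@]2(C)[C@@H]1CCOCc1ccccc1 | intermediate
17 | (4aS,5S,8aS)-5-[2-(benzyloxy)ethyl]-3-methoxy-4a-methyl-4a,7,8,8a-tetrahydronaphthalene-1,6(4H,5H)-dione (trans-fused; C9 chain equatorial) | O=C1CC[C@@H]2C(=O)C=C(OC)C[C@@]2(C)[C@@H]1CCOCc1ccccc1 | intermediate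
18 | (4aS,5R,8aS)-5-[2-(benzyloxy)ethyl]-3-methoxy-4a-methyl-6-methylidene-4a,5,6,7,8,8a-hexahydronaphthalen-1(4H)-one | C=C1CC[C@@H]2C(=O)C=C(OC)C[C@@]2(C)[C@@H]1CCOCc1ccccc1 | intermediate
19 | tertiary allylic carbinol from 1,2-addition at C4 of 18 (C4 configuration immaterial; not isolated) | C=C1CC[C@@H]2C(C)(O)C=C(OC)C[C@@]2(C)[C@@H]1CCOCc1ccccc1 | intermediate
20 | (4aR,8R,8aS)-8-[2-(benzyloxy)ethyl]-4,8a-dimethyl-7-methylidene-4a,5,6,7,8,8a-hexahydronaphthalen-2(1H)-one | C=C1CC[C@@H]2C(C)=CC(=O)C[C@@]2(C)[C@@H]1CCOCc1ccccc1 | intermediate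
21 | (4aR,8R,8aR)-8-[2-(benzyloxy)ethyl]-4,4,8a-trimethyl-7-methylideneoctahydronaphthalen-2(1H)-one | C=C1CC[C@@H]2C(C)(C)CC(=O)C[C@@]2(C)[C@@H]1CCOCc1ccccc1 | intermediate
22 | (2R,4aR,8R,8aR)-8-(2-hydroxyethyl)-4,4,8a-trimethyl-7-methylidenedecahydronaphthalen-2-ol | C=C1CC[C@@H]2C(C)(C)C[C@@H](O)C[C@@]2(C)[C@@H]1CCO | intermediate
23 | (2R,4aR,8R,8aR)-8-(2-iodoethyl)-4,4,8a-trimethyl-7-methylidenedecahydronaphthalen-2-ol | C=C1CC[C@@H]2C(C)(C)C[C@@H](O)C[C@@]2(C)[C@@H]1CCI | intermediate
24 | triethyl{[(2R,4aR,8R,8aR)-8-(2-iodoethyl)-4,4,8a-trimethyl-7-methylidenedecahydronaphthalen-2-yl]oxy}silane | C=C1CC[C@@H]2C(C)(C)C[C@@H](O[Si](CC)(CC)CC)C[C@@]2(C)[C@@H]1CCI | intermediate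
25 | ethyl 4-chloro-3-oxobutanoate | CCOC(=O)CC(=O)CCl | starting material
26 | 2-(trimethylsilyl)ethan-1-ol | C[Si](C)(C)CCO | starting material
27 | 2-(trimethylsilyl)ethyl 4-chloro-3-oxobutanoate | C[Si](C)(C)CCOC(=O)CC(=O)CCl | intermediate
28 | 2-(trimethylsilyl)ethyl 4-(acetyloxy)-3-oxobutanoate | CC(=O)OCC(=O)CC(=O)OCC[Si](C)(C)C | intermediate
29 | 2-(trimethylsilyl)ethyl (2E)-4-(acetyloxy)-3-[(4-methylbenzenesulfonyl)oxy]but-2-enoate | CC(=O)OC/C(OS(=O)(=O)c1ccc(C)cc1)=C\C(=O)OCC[Si](C)(C)C | intermediate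
30 | alkylzinc iodide from 24 (C12–ZnI; not isolated) | C=C1CC[C@@H]2C(C)(C)C[C@@H](O[Si](CC)(CC)CC)C[C@@]2(C)[C@@H]1CC[Zn]I | intermediate
31 | 2-(trimethylsilyl)ethyl (2Z)-3-[(acetyloxy)methyl]-5-[(1R,4aR,7R,8aR)-5,5,8a-trimethyl-2-methylidene-7-[(triethylsilyl)oxy]decahydronaphthalen-1-yl]pent-2-enoate | C=C1CC[C@@H]2C(C)(C)C[C@@H](O[Si](CC)(CC)CC)C[C@@]2(C)[C@@H]1CC/C(=C/C(=O)OCC[Si](C)(C)C)COC(C)=O | intermediate
32 | (2Z)-3-[(acetyloxy)methyl]-5-[(1R,4aR,7R,8aR)-7-hydroxy-5,5,8a-trimethyl-2-methylidenedecahydronaphthalen-1-yl]pent-2-enoic acid | C=C1CC[C@@H]2C(C)(C)C[C@@H](O)C[C@@]2(C)[C@@H]1CC/C(=C/C(=O)O)COC(C)=O | target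

**Step count and risks**

Total steps: 20. Longest linear sequence: 17 (steps 1–15, 19, 20); the coupling partner 29 is made in 3 steps (16–18).

Steps most likely to fail:

Step 7 (proposed new method). The vinylketene may be lost to dimerisation or oligomerisation before it is captured, or the cascade may stall at the vinylcyclobutanone because the 1,3-acyl shift is slower than cycloreversion. The fallback runs the same bond changes stepwise with known chemistry, setting out from 9 and coming back at 14. Phosphine-catalysed addition of 9 to methyl but-2-ynoate (PMe3 cat.) should give the (E)-β-alkoxycrotonate F1. Saponification (LiOH) gives the acid F2, and oxalyl chloride the acid chloride F3. Slow addition of F3 to Et3N in toluene at 80 °C generates ketene 12 by the classical 1,4-dehydrochlorination, and the known intramolecular vinylketene–alkene [2+2] gives vinylcyclobutanone 13, which is isolated at this temperature. Reduction with LiBH(s-Bu)3 gives the vinylcyclobutanol F4. Its potassium alkoxide (KH, 18-crown-6, THF, 23 °C) undergoes the known alkoxide-accelerated 1,3-shift of 2-vinylcyclobutanols to the bridged cyclohexenol F5, and Dess–Martin oxidation returns ketone 14.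

Step 6. Exchange with the hindered secondary alcohol may be slow, and the acid may instead hydrate or open the strained cyclobutenone. The fallback builds the cyclobutenone on the oxygen of 9, setting out from 9 and coming back at 11. KH and trichloroethylene give the (E)-1,2-dichlorovinyl ether F6. n-BuLi (2 equiv, −78 °C, then MeOH) gives the ethynyl ether F7. Ketene (gas, CH2Cl2, 0 °C) adds to the alkoxyacetylene in the known [2+2] that delivers 3-alkoxycyclobutenones, here 11.

Step 12. The cuprate may fail to attack the congested C4 (flanked by the ring-fusion carbon C5), and enolisation or 1,2-addition may take over. The fallback makes the second methyl by electrophilic cyclopropanation and reductive opening, setting out from 20 and coming back at 22. Luche reduction (NaBH4, CeCl3, MeOH) gives the allylic alcohol F8. Hydroxyl-directed Simmons–Smith cyclopropanation (Et2Zn, CH2I2), much faster at the allylic alcohol than at the exocyclic alkene, gives the cyclopropyl carbinol F9, and Dess–Martin oxidation gives the cyclopropyl ketone F10. Li/NH3 with t-BuOH then cleaves the exocyclic cyclopropane bond that overlaps with the carbonyl (giving the C4 gem-dimethyl group), reduces the C2 ketone to the equatorial alcohol and removes the benzyl group, giving 22 directly.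

Further compounds
F1 | step 7 | methyl (2E)-3-{[(1S,2S)-2-[2-(benzyloxy)ethyl]-3-methylcyclohex-3-en-1-yl]oxy}but-2-enoate | COC(=O)/C=C(\C)O[C@H]1CCC=C(C)[C@@H]1CCOCc1ccccc1
F2 | step 7 | (2E)-3-{[(1S,2S)-2-[2-(benzyloxy)ethyl]-3-methylcyclohex-3-en-1-yl]oxy}but-2-enoic acid | OC(=O)/C=C(\C)O[C@H]1CCC=C(C)[C@@H]1CCOCc1ccccc1
F3 | step 7 | (2E)-3-{[(1S,2S)-2-[2-(benzyloxy)ethyl]-3-methylcyclohex-3-en-1-yl]oxy}but-2-enoyl chloride | ClC(=O)/C=C(\C)O[C@H]1CCC=C(C)[C@@H]1CCOCc1ccccc1
F4 | step 7 | bridged 2-vinylcyclobutanol from reduction of 13 at C4 (C4 configuration immaterial) | OC1[C@H]2C(=C)O[C@H]3CC[C@@H]1[C@]2(C)[C@@H]3CCOCc1ccccc1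
F5 | step 7 | bridged cyclohexenol: C4 alcohol corresponding to ketone 14 (C4 configuration immaterial) | OC1CC2=C[C@@]3(C)[C@H](CCOCc4ccccc4)[C@@H](O2)CC[C@@H]13
F6 | step 6 | (E)-1,2-dichlorovinyl ether of 9 | Cl/C=C(/Cl)O[C@H]1CCC=C(C)[C@@H]1CCOCc1ccccc1
F7 | step 6 | ethynyl ether of 9 | C#CO[C@H]1CCC=C(C)[C@@H]1CCOCc1ccccc1
F8 | step 12 | allylic alcohol from 1,2-reduction of 20 at C2 (C2 configuration immaterial) | C=C1CC[C@@H]2C(C)=CC(O)C[C@@]2(C)[C@@H]1CCOCc1ccccc1
F9 | step 12 | 3,4-methano carbinol: cyclopropane across C3–C4 cis to the C2 hydroxyl (new centres immaterial) | C=C1CC[C@@H]2C3(C)CC3C(O)C[C@@]2(C)[C@@H]1CCOCc1ccccc1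
F10 | step 12 | 3,4-methano-2-ketone: cyclopropyl ketone corresponding to F9 | C=C1CC[C@@H]2C3(C)CC3C(=O)C[C@@]2(C)[C@@H]1CCOCc1ccccc1
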